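**Plan**
- Retrosynthetic cuts, in order: (a) the ester bond at O8, which releases the (E)-4-hydroxy-2-(hydroxymethyl)but-2-enoic acid as its seven-membered acetonide; (b) the two hydrogens on C11/C13, back to the α-methylene lactone; (c) the lactone bond C12–O6 and the oxygens on C6, C8 and C12, back to germacrene A; (d) the ring bond C6–C7, which opens the ten-membered ring to farnesyl diphosphate.
- Enabling feature: the carbocycle C1–C10 with its E alkenes C1=C10 and C4=C5, the methyls on C4 and C10 and the three-carbon unit C11–C13 on C7 is an intact head-to-tail farnesyl chain, and ring bond C6–C7 is the farnesyl C1–C10 bond.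
- Forward order: farnesol is turned into its diphosphate; germacrene A synthase closes the ten-membered carbocycle first; three cytochrome P450s oxidise C12, C8 and C6, the last one closing the γ-lactone second; conjugate reduction, esterification of O8 and acetonide cleavage finish the route.
- Stereochemistry: C7 from the synthase; C8 (oxygen β) and C6 (oxygen α) from the two hydroxylases; C11 from face-selective protonation in the NaBH4 reduction; the ring alkenes from (2E,6E)-farnesol; the side-chain E alkene from syn-hydrostannation of a symmetrical alkyne, then locked in the dioxepine ring.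

Key step: step 3

Assumption: the recombinant enzymes (germacrene A synthase and the three cytochrome P450s, each with a P450 reductase) are treated as catalysts obtained by routine heterologous expression, and compound 3 is drawn as the free acid although it is isolated and used as its triammonium salt.

**Route**

Step 1
Reactants: 1 (2E,6E)-farnesol
Product: 2 (2E,6E)-farnesyl chloride
Conditions: NCS, Me2S, CH2Cl2, −40 to 0 °C
Reagents that add atoms: N-chlorosuccinimide, O=C1CCC(=O)N1Cl
Why: Corey–Kim chlorination, in which the alkoxysulfonium salt of the primary allylic alcohol is displaced by chloride in an SN2 step, so neither allylic transposition nor loss of the 2E geometry is expected under these cold, non-acidic conditions.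

Step 2
Reactants: 2 (2E,6E)-farnesyl chloride
Product: 3 (2E,6E)-farnesyl diphosphate (triammonium salt)
Conditions: (Bu4N)3HP2O7, MeCN, rt; cation-exchange resin (NH4+ form), 25 mM NH4HCO3 in 2% i-PrOH/H2O; cellulose chromatography; lyophilisation
Reagents that add atoms: tris(tetrabutylammonium) hydrogen diphosphate, CCCC[N+](CCCC)(CCCC)CCCC.CCCC[N+](CCCC)(CCCC)CCCC.CCCC[N+](CCCC)(CCCC)CCCC.OP(=O)([O-])OP(=O)([O-])[O-]
Why: SN2 displacement of the primary allylic chloride by the soluble, weakly basic diphosphate anion is the standard diphosphorylation of allylic halides and leaves the three alkenes untouched; cation exchange supplies the water-soluble ammonium salt that the enzyme accepts.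

Step 3
Reactants: 3 (2E,6E)-farnesyl diphosphate
Product: 4 (+)-(R)-germacrene A
Conditions: recombinant (+)-germacrene A synthase of chicory (His-tagged, from E. coli), 25 mM HEPES pH 7.5, 10 mM MgCl2, 5 mM DTT, 10% glycerol, pentane overlay, 30 °C; cold pentane extraction, short neutral alumina plug
Reagents that add atoms: none
Why: This is a class 1 terpene synthase cyclization, a cation–alkene macrocyclization that is the native reaction of this enzyme on this substrate: the magnesium ions held by the aspartate-rich motifs ionize the diphosphate to the (2E,6E)-farnesyl allyl cation, the distal C10=C11 alkene (farnesyl numbering) attacks C1, and the tertiary C11 cation loses a proton from one of its methyl groups to give the isopropenyl group. The ten-membered ring closes by 1,10 closure in which the attacking alkene stays exocyclic to the new ring (10-exo, Markovnikov sense) and the allyl cation is captured at its primary terminus, so the former C2=C3 alkene ends up E inside the ring. The one new stereocentre, germacrane C7 (farnesyl C10), is set as R because the enzyme pocket folds the chain so that only one face of the C10=C11 alkene can reach C1. The step needs 1,10 closure in preference to 1,11 or 1,6 closure, retention of both E alkenes, and a clean terminating deprotonation instead of hydride shifts, further cyclization or water capture; the E,E geometry of 3 and the product specificity of the Asteraceae synthase secure all three. The pentane overlay removes 4 from the aqueous phase as it forms, which protects it from proton-induced transannular cyclization, and cold handling avoids its Cope rearrangement to β-elemene.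

Step 4
Reactants: 4 (+)-(R)-germacrene A
Product: 7 germacrene A acid, via germacratrien-12-ol 5 (not isolated), via germacratrien-12-al 6 (not isolated)
Conditions: yeast microsomes containing chicory germacrene A oxidase (a CYP71 family P450) and the reductase ATR1, NADPH (cat.), glucose 6-phosphate, glucose-6-phosphate dehydrogenase, air, 50 mM HEPES pH 7.5, 2% DMSO, 30 °C; EtOAc extraction at pH 6, 4 °C
Reagents that add atoms: dioxygen, O=O
Why: Cytochrome P450 hydroxylation (hydrogen abstraction and oxygen rebound at the ferryl-oxo haem, tetravalent iron) is repeated three times by the same oxidase at the allylic C12 methyl of the isopropenyl group, which is the native reaction of germacrene A oxidase and leaves C7 and both ring alkenes untouched.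

Step 5
Reactants: 7 germacrene A acid
Product: 8 8β-hydroxygermacrene A acid
Conditions: yeast microsomes containing CYP71BL1 (sunflower germacrene A acid 8β-hydroxylase) and ATR1, NADPH (cat.), glucose 6-phosphate, glucose-6-phosphate dehydrogenase, air, 50 mM HEPES pH 7.5, 30 °C; EtOAc extraction at pH 6, 4 °C
Reagents that add atoms: dioxygen, O=O
Why: Native regio- and stereoselective P450 C–H hydroxylation with retention: CYP71BL1 binds the acid so that only the 8β hydrogen faces the ferryl oxygen, which sets C8 with its hydroxyl β, cis to the C7 side chain.

Step 6
Reactants: 8 8β-hydroxygermacrene A acid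
Product: 10 eupatolide, via 6α,8β-dihydroxygermacrene A acid 9 (not isolated)
Conditions: yeast microsomes containing CYP71DD6 (sunflower eupatolide synthase) and ATR1, NADPH (cat.), glucose 6-phosphate, glucose-6-phosphate dehydrogenase, air, 50 mM HEPES pH 7.5, 30 °C; EtOAc extraction
Reagents that add atoms: dioxygen, O=O
Why: CYP71DD6 hydroxylates the allylic C6 position on the α face (oxygen rebound with retention, setting C6), and the 6α-hydroxy acid then closes spontaneously to the γ-lactone by attack of O6 on C12 (5-exo-trig acyl substitution), trans-fused because O6 is α and the C7 side chain β; this is the native eupatolide-forming reaction.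

Step 7
Reactants: 10 eupatolide
Product: 11 11βH,13-dihydroeupatolide
Conditions: NaBH4, MeOH, 0 °C; AcOH quench
Reagents that add atoms: none
Why: Conjugate reduction of an α-methylene-γ-lactone: hydride adds to the exocyclic C13 and methanol protonates the lactone enolate at C11 on the β face, the face of the 8β-hydroxyl, which leaves the new methyl α and trans to the C7–C8 bond (11S), the usual outcome for trans-fused 12,6-germacranolides.

Step 8
Reactants: 12 2-butyne-1,4-diol
Product: 13 (E)-2-(tributylstannyl)but-2-ene-1,4-diol
Conditions: Bu3SnH, PdCl2(PPh3)2 (2 mol %), THF, 0 °C to rt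
Reagents that add atoms: tributylstannane, CCCC[SnH](CCCC)CCCC
Why: Palladium-catalysed hydrostannation (the divalent palladium salt is reduced by the stannane to zerovalent palladium, which adds Sn–H syn across the alkyne) puts the two hydroxymethyl groups cis, and the symmetrical alkyne leaves no regiochemical question.

Step 9
Reactants: 13 (E)-2-(tributylstannyl)but-2-ene-1,4-diol
Product: 14 2,2-dimethyl-5-(tributylstannyl)-4,7-dihydro-1,3-dioxepine
Conditions: 2,2-dimethoxypropane, PPTS (cat.), CH2Cl2, rt
Reagents that add atoms: 2,2-dimethoxypropane, COC(C)(C)OC
Why: Acid-catalysed transacetalisation closes the seven-membered acetonide, which is possible only because the two hydroxymethyl groups are cis, and the ring then locks the alkene geometry for the rest of the route.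

Step 10
Reactants: 14 2,2-dimethyl-5-(tributylstannyl)-4,7-dihydro-1,3-dioxepine
Product: 16 2,2-dimethyl-4,7-dihydro-1,3-dioxepine-5-carboxylic acid, via 5-lithiodioxepine 15 (not isolated)
Conditions: n-BuLi, THF, −78 °C; CO2 (g), −78 to 0 °C; cold 1 M HCl to pH 4
Reagents that add atoms: carbon dioxide, O=C=O
Why: Tin–lithium exchange gives the ring-held alkenyllithium, which is carboxylated by CO2 with retention at the sp2 carbon, and the low temperature suppresses β-elimination of the allylic alkoxide.

Step 11
Reactants: 11 11βH,13-dihydroeupatolide; 16 2,2-dimethyl-4,7-dihydro-1,3-dioxepine-5-carboxylic acid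
Product: 17 8-O-(2,2-dimethyl-4,7-dihydro-1,3-dioxepine-5-carbonyl)-11βH,13-dihydroeupatolide
Conditions: DCC, DMAP, CH2Cl2, 0 °C to rt
Reagents that add atoms: none
Why: Steglich esterification (O-acylisourea, then acylpyridinium) acylates the secondary 8β-hydroxyl on oxygen, so C8 keeps its configuration, and the absence of a stoichiometric amine base together with the ring-locked alkene guards against deconjugation or E/Z drift of the acyl group.

Step 12
Reactants: 17 8-O-(2,2-dimethyl-4,7-dihydro-1,3-dioxepine-5-carbonyl)-11βH,13-dihydroeupatolide
Product: 18 CNP0272217.1 (11βH,13-dihydroeupatoriopicrin)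
Conditions: PPTS (cat.), MeOH, rt
Reagents that add atoms: none
Why: Acid-catalysed transacetalisation to methanol frees the labile seven-membered acetonide as the diol with the E geometry intact, and the weak pyridinium acid should spare the lactone, the ester and the acid-sensitive 1(10),4-diene.

**Compound list**
1 | (2E,6E)-farnesol | CC(C)=CCC/C(C)=C/CC/C(C)=C/CO | starting material
2 | (2E,6E)-farnesyl chloride | CC(C)=CCC/C(C)=C/CC/C(C)=C/CCl | intermediate
3 | (2E,6E)-farnesyl diphosphate (used as the triammonium salt, drawn as the free acid) | CC(C)=CCC/C(C)=C/CC/C(C)=C/COP(=O)(O)OP(=O)(O)O | intermediate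
4 | (+)-(R)-germacrene A, germacra-1(10)E,4E,11-triene with 7αH | C/C1=C\C[C@H](C(C)=C)CC/C(C)=C/CC1 | intermediate
5 | germacra-1(10)E,4E,11(13)-trien-12-ol (7αH), not isolated | C/C1=C\C[C@H](C(=C)CO)CC/C(C)=C/CC1 | intermediate
6 | germacra-1(10)E,4E,11(13)-trien-12-al (7αH), not isolated | C/C1=C\C[C@H](C(=C)C=O)CC/C(C)=C/CC1 | intermediate
7 | germacrene A acid, germacra-1(10)E,4E,11(13)-trien-12-oic acid (7αH) | C/C1=C\C[C@H](C(=C)C(=O)O)CC/C(C)=C/CC1 | intermediate
8 | 8β-hydroxygermacrene A acid | C/C1=C\C[C@H](C(=C)C(=O)O)[C@H](O)C/C(C)=C/CC1 | intermediate
9 | 6α,8β-dihydroxygermacrene A acid, not isolated | C/C1=C\[C@@H](O)[C@H](C(=C)C(=O)O)[C@H](O)C/C(C)=C/CC1 | intermediate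
10 | eupatolide (8β-hydroxycostunolide; 6R,7R,8R) | C/C1=C\[C@H]2OC(=O)C(=C)[C@@H]2[C@H](O)C/C(C)=C/CC1 | intermediate
11 | 11βH,13-dihydroeupatolide (6R,7R,8R,11S) | C/C1=C\[C@H]2OC(=O)[C@@H](C)[C@@H]2[C@H](O)C/C(C)=C/CC1 | intermediate
12 | 2-butyne-1,4-diol | OCC#CCO | starting material
13 | (E)-2-(tributylstannyl)but-2-ene-1,4-diol (hydroxymethyl groups cis) | OC/C=C(/[Sn](CCCC)(CCCC)CCCC)CO | intermediate
14 | 2,2-dimethyl-5-(tributylstannyl)-4,7-dihydro-1,3-dioxepine | CC1(C)OCC=C([Sn](CCCC)(CCCC)CCCC)CO1 | intermediate
15 | 5-lithio-2,2-dimethyl-4,7-dihydro-1,3-dioxepine, not isolated | [Li]C1=CCOC(C)(C)OC1 | intermediate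
16 | 2,2-dimethyl-4,7-dihydro-1,3-dioxepine-5-carboxylic acid | CC1(C)OCC=C(C(=O)O)CO1 | intermediate
17 | 8-O-(2,2-dimethyl-4,7-dihydro-1,3-dioxepine-5-carbonyl)-11βH,13-dihydroeupatolide | C/C1=C\[C@H]2OC(=O)[C@@H](C)[C@@H]2[C@H](OC(=O)C3=CCOC(C)(C)OC3)C/C(C)=C/CC1 | intermediate
18 | CNP0272217.1, 8β-[(E)-4-hydroxy-2-(hydroxymethyl)but-2-enoyloxy]-11βH,13-dihydrocostunolide (6R,7R,8R,11S) | C/C1=C\[C@H]2OC(=O)[C@@H](C)[C@@H]2[C@H](OC(=O)/C(=C/CO)CO)C/C(C)=C/CC1 | target

**Step count and risks**

Total step count: 12. Longest linear sequence: 9 steps (steps 1–7, 11 and 12, from farnesol); the side-chain acid takes 3 steps (8–10).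

The three steps most likely to fail:

Step 6. The membrane-bound P450 may turn over slowly and uncouple in a cell-free preparation while the labile hydroxy acid 8 undergoes proton-induced transannular cyclization, and part of the dihydroxy acid may close onto O8 instead of O6. The fallback moves the whole oxidative block into living yeast. It leaves the route at 3, which a Saccharomyces cerevisiae strain with raised farnesyl diphosphate supply makes itself from glucose through the mevalonate pathway. The strain co-expresses germacrene A synthase, germacrene A oxidase, CYP71BL1, CYP71DD6 and a P450 reductase and is grown in medium buffered at pH 7.5. Intermediates 4 to 9 never leave the cell, the cofactor comes from metabolism, and the ring closure 3 to 4 is the same enzymatic event. Ethyl acetate extraction of the culture rejoins the route at 10. This fallback makes no new compound (F0).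

Step 7. Protonation of the lactone enolate may show poor facial selectivity and give the C11 epimer, the methoxide formed may trigger migration of the lactone from O6 to the free O8, and the lactone carbonyl may be reduced further. The fallback is a hydroxyl-directed homogeneous hydrogenation that sets out from 10 and returns directly at 11: H2 (1 atm), [Rh(nbd)(dppb)]BF4 (a cationic complex of monovalent rhodium), CH2Cl2, rt, stopped after one equivalent of hydrogen. The 8β-hydroxyl, homoallylic to C11=C13, binds rhodium and delivers both hydrogens to the β face of the exocyclic alkene, giving 11βH without hydride or base. The 1,1-disubstituted acrylate-type alkene should react well before the trisubstituted ring alkenes. This fallback makes no new compound (F0).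

Step 12. Proton-induced transannular cyclization of the 1(10),4-diene to eudesmane-type products may compete with a slow transacetalisation, and the side-chain ester may undergo methanolysis. The fallback replaces the acid-labile acetonide by silyl ethers that are removed with fluoride. It sets out from 13: TBSCl and imidazole in DMF give (E)-1,4-bis(tert-butyldimethylsilyloxy)-2-(tributylstannyl)but-2-ene F1. Tin–lithium exchange (n-BuLi, THF, −78 °C, where the alkenyllithium keeps its geometry) and CO2 give (E)-4-(tert-butyldimethylsilyloxy)-2-(tert-butyldimethylsilyloxymethyl)but-2-enoic acid F2. Steglich esterification of F2 with 11 (DCC, DMAP, CH2Cl2) gives the bis-silyl ester of 11βH,13-dihydroeupatolide F3. TBAF buffered with AcOH in THF at 0 °C then removes both silyl groups under near-neutral conditions and returns to the route at 18.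

Further compounds
F0 | step 6 | none | none
F0 | step 7 | none | none
F1 | step 12 | (E)-1,4-bis(tert-butyldimethylsilyloxy)-2-(tributylstannyl)but-2-ene | CC(C)(C)[Si](C)(C)OC/C=C(/[Sn](CCCC)(CCCC)CCCC)CO[Si](C)(C)C(C)(C)C
F2 | step 12 | (E)-4-(tert-butyldimethylsilyloxy)-2-(tert-butyldimethylsilyloxymethyl)but-2-enoic acid | CC(C)(C)[Si](C)(C)OC/C=C(/C(=O)O)CO[Si](C)(C)C(C)(C)C
F3 | step 12 | 8-O-[(E)-4-(tert-butyldimethylsilyloxy)-2-(tert-butyldimethylsilyloxymethyl)but-2-enoyl]-11βH,13-dihydroeupatolide | C/C1=C\[C@H]2OC(=O)[C@@H](C)[C@@H]2[C@H](OC(=O)/C(=C/CO[Si](C)(C)C(C)(C)C)CO[Si](C)(C)C(C)(C)C)C/C(C)=C/CC1
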